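**Plan**
1. Retrosynthesis: the O–Si bond and the C2–H/C3–H pair go first (flavanone → silyl-protected flavone). Ring C is then cut at C4a–C4, C4–C3 and O1–C2. This is possible because C4 is a carbonyl carbon held between C4a of ring A and C3, while C2 carries O1 and the phenyl group, so ring C is the sum of an ortho-iodophenol, CO and phenylacetylene.
2. The iodophenol is cut at C–I and at the aryl–CH2 bond of the side chain, back to the methoxymethyl ether of 3,5-dimethoxyphenol and prenyl bromide. The carbinol C–O bond comes from epoxidation of the prenyl alkene.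
3. Forward: ring A is bought; the prenyl chain is joined by directed lithiation and converted into the (S)-isopropenyl carbinol; a second lithiation puts iodine at the future C4a; ring C is closed by the carbonylative three-component annulation; C2 is reduced last.
4. Stereochemistry: the carbinol centre (S) comes from a Shi epoxidation followed by an epoxide isomerization that leaves its C–O bond untouched. C2 (S) comes from a ligand-controlled CuH conjugate reduction of the flat flavone.

Key step: step 8

Assumption: the L-fructose-derived ketone catalyst of the Shi epoxidation (mirror image of the common D-fructose-derived one, accessible from L-sorbose) is taken as purchasable.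

**Step 1**
Reactants: 1 3,5-dimethoxyphenol
Product: 2 1,3-dimethoxy-5-(methoxymethoxy)benzene
Conditions: MOMCl, i-Pr2NEt, CH2Cl2, 0 °C → rt
Reagents that add atoms: chloromethyl methyl ether (MOMCl), COCCl
Why: Williamson-type O-alkylation of the phenol with the α-chloro ether gives the aryl acetal, which later serves as the stronger of the oxygen directors in both lithiations.

**Step 2**
Reactants: 2 1,3-dimethoxy-5-(methoxymethoxy)benzene; 3 prenyl bromide (1-bromo-3-methylbut-2-ene)
Product: 6 1,5-dimethoxy-3-(methoxymethoxy)-2-(3-methylbut-2-en-1-yl)benzene, via aryllithium 4 (not isolated), via arylcopper 5 (not isolated)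
Conditions: n-BuLi, THF, 0 °C; CuBr·SMe2, −78 → −40 °C; then 3, −78 °C → rt
Reagents that add atoms: none
Why: Directed ortho-metalation should remove the proton flanked by OMOM and OMe (the chelating acetal outranks methoxy as director, and two such positions compete with one methoxy/methoxy position), and transmetalation to the arylcopper lets the allylic substitution of prenyl bromide occur at the primary carbon (SN2, not SN2′).

**Step 3**
Reactants: 6 1,5-dimethoxy-3-(methoxymethoxy)-2-(3-methylbut-2-en-1-yl)benzene
Product: 7 (3S)-3-{[2,4-dimethoxy-6-(methoxymethoxy)phenyl]methyl}-2,2-dimethyloxirane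
Conditions: L-fructose-derived Shi ketone (30 mol %), KHSO5 (as 2KHSO5·KHSO4·K2SO4), K2CO3, Bu4NHSO4, MeCN–CH2(OMe)2–aq. Na2B4O7 buffer (pH ≈ 10.5), 0 °C
Reagents that add atoms: potassium peroxymonosulfate (KHSO5), [K+].[O-]S(=O)(=O)OO
Why: Shi asymmetric epoxidation, in which the chiral dioxirane transfers oxygen to the trisubstituted alkene through a spiro transition state; the D-fructose-derived ketone gives the R epoxide carbon with alkenes of this substitution pattern, so its mirror image should give the required S centre, and the basic buffer spares the acetal.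

**Step 4**
Reactants: 7 (3S)-3-{[2,4-dimethoxy-6-(methoxymethoxy)phenyl]methyl}-2,2-dimethyloxirane
Product: 8 (2S)-1-[2,4-dimethoxy-6-(methoxymethoxy)phenyl]-3-methylbut-3-en-2-ol
Conditions: Et2AlCl, lithium 2,2,6,6-tetramethylpiperidide (from the amine and n-BuLi), toluene, 0 °C; aq. potassium sodium tartrate
Reagents that add atoms: none
Why: Aluminium amide-mediated epoxide-to-allylic alcohol isomerization, in which aluminium binds the epoxide oxygen and the amide removes a methyl proton in a cyclic syn-elimination that breaks the tertiary C–O bond, so the secondary C–O bond keeps its S configuration.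

**Step 5**
Reactants: 8 (2S)-1-[2,4-dimethoxy-6-(methoxymethoxy)phenyl]-3-methylbut-3-en-2-ol
Product: 9 tert-butyl{[(2S)-1-[2,4-dimethoxy-6-(methoxymethoxy)phenyl]-3-methylbut-3-en-2-yl]oxy}dimethylsilane
Conditions: TBSCl, imidazole, DMF, rt
Reagents that add atoms: tert-butyldimethylsilyl chloride (TBSCl), CC(C)(C)[Si](C)(C)Cl
Why: Standard silylation of a secondary alcohol (silyl chloride–imidazole), masking the hydroxyl against n-BuLi, the carbonylation and the copper hydride.

**Step 6**
Reactants: 9 tert-butyl{[(2S)-1-[2,4-dimethoxy-6-(methoxymethoxy)phenyl]-3-methylbut-3-en-2-yl]oxy}dimethylsilane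
Product: 11 tert-butyl{[(2S)-1-[3-iodo-4,6-dimethoxy-2-(methoxymethoxy)phenyl]-3-methylbut-3-en-2-yl]oxy}dimethylsilane, via aryllithium 10 (not isolated)
Conditions: n-BuLi, THF, 0 °C; I2, −78 °C → rt; aq. Na2S2O3
Reagents that add atoms: iodine (I2), II
Why: A second directed ortho-metalation at the one remaining position flanked by OMOM and OMe, followed by iodinolysis of the aryllithium, places iodine at the future C4a; the methoxy/methoxy-flanked position is the less activated site.

**Step 7**
Reactants: 11 tert-butyl{[(2S)-1-[3-iodo-4,6-dimethoxy-2-(methoxymethoxy)phenyl]-3-methylbut-3-en-2-yl]oxy}dimethylsilane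
Product: 13 2-[(2S)-2-(tert-butyldimethylsilyloxy)-3-methylbut-3-en-1-yl]-6-iodo-3,5-dimethoxyphenol, via aryl trimethylsilyl ether 12 (not isolated)
Conditions: TMSOTf, 2,2′-bipyridyl, MeCN, 0 °C → rt; then H2O
Reagents that add atoms: none
Why: Chemoselective cleavage of an aryl methoxymethyl ether with silyl triflate–2,2′-bipyridyl, in which the buffered silyl triflate activates the acetal oxygen and gives the aryl silyl ether (hydrolysed on work-up) in a medium not protic enough to remove the secondary silyl ether.

**Step 8**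
Reactants: 13 2-[(2S)-2-(tert-butyldimethylsilyloxy)-3-methylbut-3-en-1-yl]-6-iodo-3,5-dimethoxyphenol; 14 phenylacetylene; 15 carbon monoxide
Product: 18 8-[(2S)-2-(tert-butyldimethylsilyloxy)-3-methylbut-3-en-1-yl]-5,7-dimethoxy-2-phenyl-4H-chromen-4-one, via hydroxyaryl ynone 16 (not isolated), via enaminone 17 (not isolated)
Conditions: PdCl2(PPh3)2 (5 mol %), CO (20 bar), Et2NH, 120 °C
Reagents that add atoms: none
Why: Zerovalent palladium, formed in situ from the divalent precatalyst, inserts into the C–I bond of 13, CO insertion gives an aroylpalladium iodide, and coupling with phenylacetylene (deprotonated by Et2NH) releases ynone 16, so C4a–C4 and C4–C3 are made in one catalytic cycle. Et2NH then adds to the ynone to give enaminone 17, and the phenol oxygen attacks the amine-bearing carbon and expels Et2NH, which forms O1–C2 and closes ring C by a 6-endo-trig addition–elimination. The closest known reaction type is the carbonylative Sonogashira coupling–cyclization of ortho-iodophenols with terminal alkynes to chromones. No stereocenter is created. Two selectivities are needed: CO insertion must precede alkynylation (direct coupling would lead to a benzofuran), which the CO pressure, the copper-free medium and the electron-rich aryl–palladium bond should favour, and closure must be 6-endo, not 5-exo to the aurone, which passage through the enaminone in the secondary amine secures. Because iodine stands between the hydroxyl and a methoxy group and meta to the side chain, only the 8-substituted 5,7-dimethoxy pattern can form, and the alkene and silyl ether are out of reach of the acylpalladium centre.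

**Step 9**
Reactants: 18 8-[(2S)-2-(tert-butyldimethylsilyloxy)-3-methylbut-3-en-1-yl]-5,7-dimethoxy-2-phenyl-4H-chromen-4-one
Product: 20 (2S)-8-[(2S)-2-(tert-butyldimethylsilyloxy)-3-methylbut-3-en-1-yl]-5,7-dimethoxy-2-phenyl-2,3-dihydro-4H-chromen-4-one, via silyl enol ether 19 (not isolated)
Conditions: Cu(OAc)2·H2O (5 mol %), (S)-DTBM-SEGPHOS (5.5 mol %), (EtO)2MeSiH, toluene, 0 °C → rt; then 1 M aq. HCl, THF, 0 °C
Reagents that add atoms: none
Why: Copper hydride-catalysed asymmetric conjugate reduction (1,4-hydrosilylation) of a chromone, in which the bisphosphine-ligated CuH adds hydride to C2 and the enolate is held as the silyl enol ether until mild acid hydrolysis, protecting it from over-reduction and ring opening; the (S)-ligand is chosen by analogy with the sense of induction in 3-substituted cycloalkenones, which maps onto hydride delivery to the Re face of C2 (2S), and the remote, isolated 1,1-disubstituted alkene and side-chain centre should not interfere.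

**Step 10**
Reactants: 20 (2S)-8-[(2S)-2-(tert-butyldimethylsilyloxy)-3-methylbut-3-en-1-yl]-5,7-dimethoxy-2-phenyl-2,3-dihydro-4H-chromen-4-one
Product: 21 (2S)-8-[(2S)-2-hydroxy-3-methylbut-3-en-1-yl]-5,7-dimethoxy-2-phenyl-2,3-dihydro-4H-chromen-4-one
Conditions: HF·pyridine, pyridine, THF, 0 °C → rt
Reagents that add atoms: none
Why: Fluoride-mediated silyl ether cleavage under weakly acidic conditions, chosen because basic fluoride could open the flavanone to the chalcone by retro-oxa-Michael reaction and erode C2.

**Compound list**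
1 | 3,5-dimethoxyphenol | COc1cc(O)cc(OC)c1 | starting material
2 | 1,3-dimethoxy-5-(methoxymethoxy)benzene | COCOc1cc(OC)cc(OC)c1 | intermediate
3 | prenyl bromide (1-bromo-3-methylbut-2-ene) | CC(C)=CCBr | starting material
4 | [2,4-dimethoxy-6-(methoxymethoxy)phenyl]lithium | COCOc1cc(OC)cc(OC)c1[Li] | intermediate (not isolated)
5 | [2,4-dimethoxy-6-(methoxymethoxy)phenyl]copper | COCOc1cc(OC)cc(OC)c1[Cu] | intermediate (not isolated)
6 | 1,5-dimethoxy-3-(methoxymethoxy)-2-(3-methylbut-2-en-1-yl)benzene | COCOc1cc(OC)cc(OC)c1CC=C(C)C | intermediate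
7 | (3S)-3-{[2,4-dimethoxy-6-(methoxymethoxy)phenyl]methyl}-2,2-dimethyloxirane | CC1(C)O[C@H]1Cc1c(OC)cc(OC)cc1OCOC | intermediate
8 | (2S)-1-[2,4-dimethoxy-6-(methoxymethoxy)phenyl]-3-methylbut-3-en-2-ol | C=C(C)[C@@H](O)Cc1c(OC)cc(OC)cc1OCOC | intermediate
9 | tert-butyl{[(2S)-1-[2,4-dimethoxy-6-(methoxymethoxy)phenyl]-3-methylbut-3-en-2-yl]oxy}dimethylsilane | C=C(C)[C@@H](O[Si](C)(C)C(C)(C)C)Cc1c(OC)cc(OC)cc1OCOC | intermediate
10 | {3-[(2S)-2-(tert-butyldimethylsilyloxy)-3-methylbut-3-en-1-yl]-4,6-dimethoxy-2-(methoxymethoxy)phenyl}lithium | C=C(C)[C@@H](O[Si](C)(C)C(C)(C)C)Cc1c(OC)cc(OC)c([Li])c1OCOC | intermediate (not isolated)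
11 | tert-butyl{[(2S)-1-[3-iodo-4,6-dimethoxy-2-(methoxymethoxy)phenyl]-3-methylbut-3-en-2-yl]oxy}dimethylsilane | C=C(C)[C@@H](O[Si](C)(C)C(C)(C)C)Cc1c(OC)cc(OC)c(I)c1OCOC | intermediate
12 | tert-butyl{[(2S)-1-[3-iodo-4,6-dimethoxy-2-(trimethylsilyloxy)phenyl]-3-methylbut-3-en-2-yl]oxy}dimethylsilane | C=C(C)[C@@H](O[Si](C)(C)C(C)(C)C)Cc1c(OC)cc(OC)c(I)c1O[Si](C)(C)C | intermediate (not isolated)
13 | 2-[(2S)-2-(tert-butyldimethylsilyloxy)-3-methylbut-3-en-1-yl]-6-iodo-3,5-dimethoxyphenol | C=C(C)[C@@H](O[Si](C)(C)C(C)(C)C)Cc1c(OC)cc(OC)c(I)c1O | intermediate (key-step precursor)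
14 | phenylacetylene | C#Cc1ccccc1 | starting material
15 | carbon monoxide | [C-]#[O+] | starting material
16 | 1-{3-[(2S)-2-(tert-butyldimethylsilyloxy)-3-methylbut-3-en-1-yl]-2-hydroxy-4,6-dimethoxyphenyl}-3-phenylprop-2-yn-1-one | C=C(C)[C@@H](O[Si](C)(C)C(C)(C)C)Cc1c(OC)cc(OC)c(C(=O)C#Cc2ccccc2)c1O | intermediate (not isolated)
17 | (2E)-1-{3-[(2S)-2-(tert-butyldimethylsilyloxy)-3-methylbut-3-en-1-yl]-2-hydroxy-4,6-dimethoxyphenyl}-3-(diethylamino)-3-phenylprop-2-en-1-one | C=C(C)[C@@H](O[Si](C)(C)C(C)(C)C)Cc1c(OC)cc(OC)c(C(=O)/C=C(/N(CC)CC)c2ccccc2)c1O | intermediate (not isolated)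
18 | 8-[(2S)-2-(tert-butyldimethylsilyloxy)-3-methylbut-3-en-1-yl]-5,7-dimethoxy-2-phenyl-4H-chromen-4-one | C=C(C)[C@@H](O[Si](C)(C)C(C)(C)C)Cc1c(OC)cc(OC)c2c1OC(c1ccccc1)=CC2=O | intermediate (key-step product)
19 | (2S)-8-[(2S)-2-(tert-butyldimethylsilyloxy)-3-methylbut-3-en-1-yl]-4-[diethoxy(methyl)silyloxy]-5,7-dimethoxy-2-phenyl-2H-chromene | C=C(C)[C@@H](O[Si](C)(C)C(C)(C)C)Cc1c(OC)cc(OC)c2c1O[C@H](c1ccccc1)C=C2O[Si](C)(OCC)OCC | intermediate (not isolated)
20 | (2S)-8-[(2S)-2-(tert-butyldimethylsilyloxy)-3-methylbut-3-en-1-yl]-5,7-dimethoxy-2-phenyl-2,3-dihydro-4H-chromen-4-one | C=C(C)[C@@H](O[Si](C)(C)C(C)(C)C)Cc1c(OC)cc(OC)c2c1O[C@H](c1ccccc1)CC2=O | intermediate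
21 | (2S)-8-[(2S)-2-hydroxy-3-methylbut-3-en-1-yl]-5,7-dimethoxy-2-phenyl-2,3-dihydro-4H-chromen-4-one | C=C(C)[C@@H](O)Cc1c(OC)cc(OC)c2c1O[C@H](c1ccccc1)CC2=O | target

**Step count**
Total: 10 steps. Longest linear sequence: 10 steps (1 → 21); prenyl bromide, phenylacetylene and carbon monoxide enter as purchased reactants.

**Steps most likely to fail**

Step 9. Hydride transfer from the ligated CuH to the electron-rich, 2-aryl-substituted vinylogous ester may be slow. Facial discrimination at C2 may be incomplete. The copper enolate may also open ring C by β-elimination of the phenoxide before it is silylated. The fallback sets out from 18. An unselective conjugate reduction with LiBH(s-Bu)3 in THF at −78 °C would give 20 together with its C2 epimer, the (2R)-silyl flavanone F1. A kinetic resolution by asymmetric transfer hydrogenation (RhCl(Cp*)[(R,R)-TsDPEN] or its mirror image, whichever reduces the 2R series faster; HCO2H–Et3N, EtOAc) would then convert the epimer into the cis-(2R,4R)-flavan-4-ol F2, which is removed by chromatography. What remains is 20, where the route is rejoined.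

Step 8. Oxidative addition into the doubly ortho-substituted, electron-rich C–I bond may be sluggish, alkynylation may outrun CO insertion, or the ynone may close 5-exo. The fallback sets out from 9 and forms the C4a–C4 bond without palladium. The aryllithium 10, generated as in step 6, would be acylated with N-methoxy-N-methyl-3-phenylprop-2-ynamide (Weinreb ketone synthesis, THF, −78 °C) to give the methoxymethyl-protected ynone F3. Acetal cleavage under the conditions of step 7 would give hydroxyaryl ynone 16. Et2NH in EtOH at rt would then take it through enaminone 17 to flavone 18, where the route is rejoined.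

Step 7. The Lewis acidic acetal cleavage may also strip the secondary silyl ether or ionize the allylic C–O bond. The fallback sets out from 11 and gives up selectivity on purpose. HCl in MeOH at rt would remove both the acetal and the silyl group to give the iodophenol alcohol F4. TBSOTf and 2,6-lutidine in CH2Cl2 would silylate both hydroxyls to give the bis(silyl ether) F5. K2CO3 in MeOH at rt would then cleave only the aryl silyl ether, returning to the route at 13.

**Further compounds**
F1 | step 9 | (2R)-8-[(2S)-2-(tert-butyldimethylsilyloxy)-3-methylbut-3-en-1-yl]-5,7-dimethoxy-2-phenyl-2,3-dihydro-4H-chromen-4-one | C=C(C)[C@@H](O[Si](C)(C)C(C)(C)C)Cc1c(OC)cc(OC)c2c1O[C@@H](c1ccccc1)CC2=O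
F2 | step 9 | (2R,4R)-8-[(2S)-2-(tert-butyldimethylsilyloxy)-3-methylbut-3-en-1-yl]-5,7-dimethoxy-2-phenyl-3,4-dihydro-2H-chromen-4-ol | C=C(C)[C@@H](O[Si](C)(C)C(C)(C)C)Cc1c(OC)cc(OC)c2c1O[C@@H](c1ccccc1)C[C@H]2O
F3 | step 8 | 1-{3-[(2S)-2-(tert-butyldimethylsilyloxy)-3-methylbut-3-en-1-yl]-4,6-dimethoxy-2-(methoxymethoxy)phenyl}-3-phenylprop-2-yn-1-one | C=C(C)[C@@H](O[Si](C)(C)C(C)(C)C)Cc1c(OC)cc(OC)c(C(=O)C#Cc2ccccc2)c1OCOC
F4 | step 7 | 2-[(2S)-2-hydroxy-3-methylbut-3-en-1-yl]-6-iodo-3,5-dimethoxyphenol | C=C(C)[C@@H](O)Cc1c(OC)cc(OC)c(I)c1O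
F5 | step 7 | tert-butyl{2-[(2S)-2-(tert-butyldimethylsilyloxy)-3-methylbut-3-en-1-yl]-6-iodo-3,5-dimethoxyphenoxy}dimethylsilane | C=C(C)[C@@H](O[Si](C)(C)C(C)(C)C)Cc1c(OC)cc(OC)c(I)c1O[Si](C)(C)C(C)(C)C
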